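## Structural features

The target is a flavone: benzo ring A is fused to 4-pyranone ring C (a chromen-4-one), and aryl ring B is attached through the C2–C1' single bond. Ring A carries 5-OH (chelated to the C4 carbonyl), 7-OH and 8-OMe and keeps only C6–H, while ring B carries 2'-OH, 4'-OMe and 5'-OMe. There is no stereocentre and no stereogenic double bond, so the problem is one of regiochemistry and of telling six oxygens apart (three free phenols, three methyl ethers). Three features are fragile: the 5,7,8-trioxygenated chromone can open at C2 in hot acid and reclose to the 5,6,7-isomer (Wessely–Moser rearrangement), the pyranone of a 2'-oxygenated flavone can be opened by hot alkali to a 1,3-diketone that may reclose onto either ring, and the para-alkoxyphenol of ring B is easily oxidised. The real difficulty is therefore to place the methoxy group at C8 and not at C6, and to unveil the 5-, 7- and 2'-hydroxyls without touching the methyl ethers or ring C. The key step exploits the fact that both ends of the C2–C1' bond are biased C–H positions. C2–H of ring C is the beta-carbon of a vinylogous ester, and C1'–H of ring B lies ortho to the 2'-oxygen (which can carry a directing carbamate) and para to the 4'-methoxy group, whereas the other ortho position, C3', is flanked by two oxygens.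

## Logic of the disconnections

**12 from 11.** Retrosynthetically a dimethylcarbamoyl group is placed on the 2'-oxygen, so the bond concerned is the acyl C–O bond of a carbamate. A free 2'-phenol would not survive a palladium/silver oxidation, and the carbamoyl group is also what steers the metal to C1'. Nothing is gained in skeleton. The demand is that hydroxide cleaves a hindered carbamate without opening ring C. For that reason the hydrolysis comes after debenzylation, so that it meets the 5,7-diphenoxide, in which C2 is a poor electrophile, and not a fully etherified flavone.

**11 from 10.** The two O–CH2Ph bonds at O5 and O7 are cut. Benzyl ethers separate these two oxygens from the three methyl ethers, tolerate weak acid and oxidant, and leave under neutral conditions. The demand is a hydrogenolysis that stops short of the C2=C3 bond and leaves the carbamate alone.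

**10 to 6 and 9.** The C2–C1' bond is cut, the strategic disconnection. It divides the molecule into two fragments of similar size, and neither needs a halide or a boron group at the carbons to be joined. Mapping C6 of 9 onto C1' gives exactly the 2'-oxy-4',5'-dimethoxy pattern of 12. The forward step must select C6 of 9 over C2 and C5, C2 of 6 over C3, and cross-coupling over homocoupling.

**9 to 7 and 8.** The carbamate C–O bond is cut, which leads to two commercial compounds. The forward step only has to acylate a phenol.

**6 to 4 (through 5).** The O1–C2 and C2–C3 bonds are cut, C2 being a one-carbon unit. This reduces the chromone to an ortho-hydroxyacetophenone in which the chelated hydroxyl becomes O1. The demand is that this hydroxyl stays free and is not alkylated by the amide acetal.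

**4 to 3.** The aryl C–OMe bond at the future C8 is cut. The oxygen thus arrives already methylated. A persulfate hydroxylation of a less protected ketone would instead leave three free phenols to be alkylated one at a time. The forward step is a CuCl-catalysed substitution at a hindered, electron-rich iodide and must outrun reduction of the C–I bond.

**3 to 2.** The C–I bond is cut. The demand is iodination ortho to the free hydroxyl and not between the two benzyloxy groups, because this site decides whether the methoxy group ends at C8 or at C6.

**2 to 1.** Two O–benzyl bonds are cut. Chelation to the acetyl group keeps the third hydroxyl free, so the same operation protects O5 and O7 and singles out the future O1.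

## Other disconnections considered

Alternative 1: Ring A is built instead of bought. The C7–C8 and C5–C6 bonds are cut, leading back to a pyranone that already carries ring B, methyl 6-[2-(benzyloxy)-4,5-dimethoxyphenyl]-2-(methoxymethyl)-4-oxo-4H-pyran-3-carboxylate A2, and to N-methoxy-N-methylacetamide A3 as the two-carbon unit.

- Forward key step: the CH2 of the methoxymethyl group of A2, vinylogous to the pyranone carbonyl, is deprotonated and acetylated by A3 (C7–C8). The methyl ketone enolate then attacks the ester in a 6-exo-trig Claisen (Dieckmann-type) closure (C5–C6), and double enolisation gives 2-[2-(benzyloxy)-4,5-dimethoxyphenyl]-5,7-dihydroxy-8-methoxychromen-4-one A1. One hydrogenolysis would finish the synthesis.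
- In its favour: the position of the 8-methoxy group is fixed by the carbon skeleton, O5 and O7 are born as free hydroxyls, and only one benzyl ether remains.
- Against it here: A2 is a pyranone with three different substituents, and its own preparation should cost at least as many steps as 6 and 9 together. The carbanion sits next to an ether oxygen and must form in competition with addition of the base to the pyranone. The acylated product is more acidic than A2, so excess base is needed. The amide adduct releases the ketone only on quenching, so ring closure probably needs a second base treatment.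
- Comparison: in regiochemical certainty for ring A and in the length of the endgame (one step against two) this alternative is better than the chosen plan. Mechanistically it relies on stoichiometric strong-base chemistry of a sensitive pyranone, against catalytic C–H chemistry; each has one step of real uncertainty. In step economy and convergence the chosen plan is expected to be ahead.

Alternative 2: The C5–O bond is cut, so the 5-hydroxyl is introduced last on 2-[8-methoxy-4-oxo-7-(pivaloyloxy)chromen-2-yl]-4,5-dimethoxyphenyl pivalate A5, a flavone assembled from a pyrogallol-type (1,2,3-trioxygenated) ketone.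

- Forward key step: [RuCl2(p-cymene)]2 (divalent ruthenium) and K2S2O8 in trifluoroacetic acid and its anhydride. The C4 carbonyl directs cycloruthenation at the peri C5–H, and oxidation with C–O bond formation gives a trifluoroacetate that is hydrolysed on work-up to 2-[5-hydroxy-8-methoxy-4-oxo-7-(pivaloyloxy)chromen-2-yl]-4,5-dimethoxyphenyl pivalate A4.
- In its favour: the 7,8-pattern comes from the starting arene, so the C6/C8 question never arises. Carbonyl-directed peri-hydroxylation of chromones is an established reaction class. Both remaining protecting groups are esters that one mild methanolysis removes.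
- Against it here: persulfate in hot trifluoroacetic acid is a strongly oxidising and acidic medium for a substrate whose ring B is a very electron-rich trioxygenated arene, so ring B oxidation or undirected acyloxylation would compete. The ring B pivalate carbonyl is a second possible directing group. The step adds an oxygen but no skeleton, so the flavone must first be built linearly (ester, diketone, cyclisation, protecting-group exchange).
- Comparison: the endgame, which avoids hot hydroxide, is better than that of the chosen plan, and the origin of the ring A pattern is at least its equal. Both plans rest on an oxygen-directed C–H metalation, but the chosen one uses it to form the central C–C bond convergently. Step counts should be about equal.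

Alternative 3: The C8–O bond is cut. The precursor is 7-(benzyloxy)-2-[2-(benzyloxy)-4,5-dimethoxyphenyl]-5-hydroxychromen-4-one A7, which could be reached from 1 by 4-O-benzylation followed by Baker–Venkataraman chemistry with the chloride of 2-(benzyloxy)-4,5-dimethoxybenzoic acid A9.

- Forward key step: Elbs oxidation. In aqueous alkali the 5-phenoxide of A7 attacks K2S2O8 through its para carbon C8, and acid hydrolysis of the aryl sulfate gives 7-(benzyloxy)-2-[2-(benzyloxy)-4,5-dimethoxyphenyl]-5,8-dihydroxychromen-4-one A6. Methylation of the non-chelated 8-hydroxyl would give 7-(benzyloxy)-2-[2-(benzyloxy)-4,5-dimethoxyphenyl]-5-hydroxy-8-methoxychromen-4-one A8, and hydrogenolysis the target.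
- In its favour: the flavone is assembled by the most dependable classical sequence. Hydroxylation can only go para to the 5-oxygen, chelation makes the methylation selective, and there is one kind of protecting group with a one-step endgame.
- Against it here: Elbs oxidations usually stop at partial conversion, and this one would be run late on the most valuable and least soluble intermediate. A6 is a hydroquinone and air-sensitive in alkali. Sulfate hydrolysis needs hot mineral acid, under which a 5,8-dihydroxyflavone can isomerise by ring opening and benzyl ethers can be lost.
- Comparison: in precedent for ring construction and in protecting-group economy this alternative is better than the chosen plan, and its regiochemical logic is at least equal. The chosen plan is more convergent and settles the oxygenation pattern early, on a simple ketone, instead of late. Total step counts are comparable once the preparation of A9 is included.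

Key step: step 6

Remark: the target is achiral, so no stereocontrol is needed; the commercial monohydrate of 1 is assumed to be dried before use.

## Route

Step 1
Reactants: 1 2',4',6'-trihydroxyacetophenone
Product: 2 1-[2,4-bis(benzyloxy)-6-hydroxyphenyl]ethanone
Conditions: BnBr (2.1 equiv), K2CO3 (2.2 equiv), DMF, 0 °C to rt
Reagents that add atoms: benzyl bromide, BrCc1ccccc1
Why: Williamson ether synthesis; the para hydroxyl and one ortho hydroxyl are alkylated, after which the last hydroxyl is locked in a hydrogen bond to the acetyl carbonyl and should resist benzylation under these mild conditions.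

Step 2
Reactants: 2 1-[2,4-bis(benzyloxy)-6-hydroxyphenyl]ethanone
Product: 3 1-[4,6-bis(benzyloxy)-2-hydroxy-3-iodophenyl]ethanone
Conditions: NIS (1.0 equiv), TFA (10 mol%), MeCN, 0 °C, dark
Reagents that add atoms: N-iodosuccinimide, O=C1CCC(=O)N1I
Why: Electrophilic aromatic iodination; dialkyl ethers of this ketone take electrophiles ortho to the chelated hydroxyl, and that site is also less crowded than the one between the two benzyloxy groups. The regiochemistry of 3 would be confirmed before the material is carried forward by NOE contacts of its single ring proton to both OCH2 groups.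

Step 3
Reactants: 3 1-[4,6-bis(benzyloxy)-2-hydroxy-3-iodophenyl]ethanone
Product: 4 1-[4,6-bis(benzyloxy)-2-hydroxy-3-methoxyphenyl]ethanone
Conditions: NaOMe (6 equiv), CuCl (30 mol%), DMF/MeOH, 110 °C, N2; then dil. HCl
Reagents that add atoms: sodium methoxide, C[O-].[Na+]
Why: Ullmann-type methoxylation of an aryl iodide by CuOMe (monovalent copper) formed from CuCl and NaOMe; the ortho-iodophenol motif is the one converted in the classical iodovanillin-to-syringaldehyde reaction, and the ketone is shielded as its phenoxide-chelated form while benzyl ethers are inert to methoxide.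

Step 4
Reactants: 4 1-[4,6-bis(benzyloxy)-2-hydroxy-3-methoxyphenyl]ethanone
Product: 6 5,7-bis(benzyloxy)-8-methoxychromen-4-one, via enaminone 5 (not isolated)
Conditions: DMF-DMA (3 equiv), toluene, 100 °C; then conc. HCl, CH2Cl2, 40 °C
Reagents that add atoms: N,N-dimethylformamide dimethyl acetal, COC(OC)N(C)C
Why: Condensation of the methyl ketone with the amide acetal gives the E-enaminone; acid then promotes conjugate addition of the ortho hydroxyl and loss of dimethylamine (addition–elimination) to close the chromone. Aryl benzyl ethers tolerate the short exposure to aqueous HCl in CH2Cl2.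

Step 5
Reactants: 7 3,4-dimethoxyphenol; 8 dimethylcarbamoyl chloride
Product: 9 3,4-dimethoxyphenyl dimethylcarbamate
Conditions: K2CO3 (1.5 equiv), MeCN, 80 °C
Reagents that add atoms: none
Why: O-acylation of a phenoxide by a carbamoyl chloride (nucleophilic acyl substitution); 8 is a carcinogenic acylating agent and is to be handled in a closed system and quenched with aqueous ammonia.

Step 6
Reactants: 6 5,7-bis(benzyloxy)-8-methoxychromen-4-one; 9 3,4-dimethoxyphenyl dimethylcarbamate (3 equiv)
Product: 10 2-[5,7-bis(benzyloxy)-8-methoxy-4-oxochromen-2-yl]-4,5-dimethoxyphenyl dimethylcarbamate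
Conditions: Pd(OAc)2 (10 mol%), AgOAc (3 equiv), PivOH, 110 °C
Reagents that add atoms: none
Why: The closest known reaction type is the Fujiwara–Moritani (dehydrogenative Heck) coupling, here merging carbamate-directed ortho C–H palladation of a phenol derivative with the oxidative C2-arylation of chromones by arenes. Pd(OAc)2 binds the carbamate carbonyl oxygen of 9 and, by carboxylate-assisted concerted metalation–deprotonation, palladates C6 to give a six-membered palladacycle. C6 is the only ortho C–H that is unhindered and para to a methoxy group; C2 lies between two oxygens and C5 is out of reach of the directing group, so direction and innate reactivity agree. The arylpalladium species adds syn across C2=C3 of 6 with the aryl group going to the electron-poor beta-carbon C2 and palladium to C3 as an enolate, which is the normal Heck polarity and fixes C2 over C3. The carbon-bound enolate equilibrates through its oxygen-bound form so that palladium can reach the face syn to C2–H, and beta-hydride elimination restores the pyranone; no ring is closed and no stereocentre remains. Zerovalent palladium is returned to divalent palladium by two equivalents of AgOAc, with pivalic acid keeping the metal electrophilic and acting as proton shuttle. Cross-coupling is favoured over homocoupling of 6 by using 9 in excess, and a second coupling is blocked because the remaining ortho C–H of 10 is flanked by the carbamate oxygen and a methoxy group. No free phenol is present, and benzyl and methyl ethers should tolerate the weakly acidic oxidising medium.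

Step 7
Reactants: 10 2-[5,7-bis(benzyloxy)-8-methoxy-4-oxochromen-2-yl]-4,5-dimethoxyphenyl dimethylcarbamate
Product: 11 2-(5,7-dihydroxy-8-methoxy-4-oxochromen-2-yl)-4,5-dimethoxyphenyl dimethylcarbamate
Conditions: H2 (1 atm), 10% Pd/C, EtOAc/MeOH, rt
Reagents that add atoms: none
Why: Catalytic hydrogenolysis of two aryl benzyl ethers; the conjugated C2=C3 bond of a 2-arylchromone, the methyl ethers and the carbamate are expected to be untouched at one atmosphere and room temperature.

Step 8
Reactants: 11 2-(5,7-dihydroxy-8-methoxy-4-oxochromen-2-yl)-4,5-dimethoxyphenyl dimethylcarbamate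
Product: 12 5,7-dihydroxy-2-(2-hydroxy-4,5-dimethoxyphenyl)-8-methoxychromen-4-one
Conditions: NaOH (2 M aq, degassed), EtOH, 80 °C, Ar; then dil. HCl to pH 3
Reagents that add atoms: none
Why: Base hydrolysis of an aryl carbamate by acyl–oxygen cleavage; the 5,7-diphenoxide formed at once makes C2 a poor electrophile and so protects ring C from hydroxide, and exclusion of air protects the electron-rich phenoxides. Methyl ethers are inert.

## Compound list

1 | 2',4',6'-trihydroxyacetophenone | CC(=O)c1c(O)cc(O)cc1O | starting material
2 | 1-[2,4-bis(benzyloxy)-6-hydroxyphenyl]ethanone | CC(=O)c1c(O)cc(OCc2ccccc2)cc1OCc1ccccc1 | intermediate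
3 | 1-[4,6-bis(benzyloxy)-2-hydroxy-3-iodophenyl]ethanone | CC(=O)c1c(O)c(I)c(OCc2ccccc2)cc1OCc1ccccc1 | intermediate
4 | 1-[4,6-bis(benzyloxy)-2-hydroxy-3-methoxyphenyl]ethanone | CC(=O)c1c(O)c(OC)c(OCc2ccccc2)cc1OCc1ccccc1 | intermediate
5 | (E)-1-[4,6-bis(benzyloxy)-2-hydroxy-3-methoxyphenyl]-3-(dimethylamino)prop-2-en-1-one | CN(C)/C=C/C(=O)c1c(O)c(OC)c(OCc2ccccc2)cc1OCc1ccccc1 | intermediate
6 | 5,7-bis(benzyloxy)-8-methoxychromen-4-one | COc1c(OCc2ccccc2)cc(OCc2ccccc2)c2c(=O)ccoc12 | intermediate
7 | 3,4-dimethoxyphenol | COc1ccc(O)cc1OC | starting material
8 | dimethylcarbamoyl chloride | CN(C)C(Cl)=O | starting material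
9 | 3,4-dimethoxyphenyl dimethylcarbamate | COc1ccc(OC(=O)N(C)C)cc1OC | intermediate
10 | 2-[5,7-bis(benzyloxy)-8-methoxy-4-oxochromen-2-yl]-4,5-dimethoxyphenyl dimethylcarbamate | COc1cc(OC(=O)N(C)C)c(-c2cc(=O)c3c(OCc4ccccc4)cc(OCc4ccccc4)c(OC)c3o2)cc1OC | intermediate
11 | 2-(5,7-dihydroxy-8-methoxy-4-oxochromen-2-yl)-4,5-dimethoxyphenyl dimethylcarbamate | COc1cc(OC(=O)N(C)C)c(-c2cc(=O)c3c(O)cc(O)c(OC)c3o2)cc1OC | intermediate
12 | 5,7-dihydroxy-2-(2-hydroxy-4,5-dimethoxyphenyl)-8-methoxychromen-4-one | COc1cc(O)c(-c2cc(=O)c3c(O)cc(O)c(OC)c3o2)cc1OC | target

## Step count and least certain steps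

Total step count: 8. Longest linear sequence: 7 steps (steps 1, 2, 3, 4, 6, 7, 8, from 1); step 5 is a one-step branch.

**Step 6 (key step).** The most likely failures are electrophilic palladation of the electron-rich chromone at C3 followed by its homocoupling, weak binding of the carbamate in pivalic acid that makes palladation of 9 slow, precipitation of zerovalent palladium as metal before turnover, and acidolysis of the peri 5-O-benzyl ether on long heating. The fallback forms the same bond with a pre-functionalised ring B. It sets out from 9 and 6 and comes back at 10. Bromination of 9 with NBS in MeCN, para to the 3-methoxy group, would give 2-bromo-4,5-dimethoxyphenyl dimethylcarbamate F1. Miyaura borylation (B2pin2, PdCl2(dppf), KOAc, dioxane, 90 °C) would give 4,5-dimethoxy-2-(4,4,5,5-tetramethyl-1,3,2-dioxaborolan-2-yl)phenyl dimethylcarbamate F2. Conjugate addition of F2 to 6 in a water-containing medium, catalysed by Pd(TFA)2 and 2,2'-bipyridine (divalent palladium), would give racemic 2-[5,7-bis(benzyloxy)-8-methoxy-4-oxo-2,3-dihydrochromen-2-yl]-4,5-dimethoxyphenyl dimethylcarbamate F3. Dehydrogenation with I2 in DMSO at 120 °C then gives 10.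

**Step 2.** Substitution may occur at the other activated site (para to the hydroxyl, between the two benzyloxy groups), or twice, because both free ring positions are strongly activated; the wrong site would end as a 6-methoxy chromone. The fallback removes the choice by symmetry. It sets out from 1 and comes back at 4. Monobenzylation of the most acidic 4-hydroxyl (BnBr, 1 equiv, K2CO3, DMF, 0 °C) would give 1-[4-(benzyloxy)-2,6-dihydroxyphenyl]ethanone F4, whose two free ring positions are equivalent. Iodination with NIS would give 1-[4-(benzyloxy)-2,6-dihydroxy-3-iodophenyl]ethanone F5. Methoxylation as in step 3 would give 1-[4-(benzyloxy)-2,6-dihydroxy-3-methoxyphenyl]ethanone F6. Benzylation of the less hindered hydroxyl, the one not flanked by the methoxy group, gives 4. The regiochemical question then moves to this last alkylation, where steric bias has to do the work.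

**Step 3.** Reductive loss of iodine can outrun C–O bond formation at a carbon flanked by two ortho substituents on an electron-rich phenoxide; this would return 2, and long heating with methoxide may also start aldol chemistry of the ketone. The fallback avoids aryl halides and sets out from 2, the compound that the failure regenerates; it comes back at 4. Magnesium-mediated ortho-formylation (MgCl2, Et3N, paraformaldehyde, MeCN, reflux), which is confined to the position next to the phenoxide, would give 3-acetyl-4,6-bis(benzyloxy)-2-hydroxybenzaldehyde F7. Dakin oxidation (H2O2, NaOH, aqueous THF, 0 °C) would give 1-[4,6-bis(benzyloxy)-2,3-dihydroxyphenyl]ethanone F8. Methylation of the non-chelated hydroxyl (MeI, 1 equiv, K2CO3, acetone, rt) gives 4. This sequence also bypasses the iodination of step 2.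

**Step 8.** Hydrolysis of the hindered, electron-rich aryl carbamate may be slow. Prolonged heating in alkali gives time for hydroxide addition at C2, with ring opening and reclosure in another sense, and for oxidation of the phenoxides if air enters. The fallback changes the directing group to an ester that leaves under mild methanolysis. It sets out from 7 and 6 and comes back at 12. Pivaloylation of 7 (PivCl, Et3N, DMAP, CH2Cl2) would give 3,4-dimethoxyphenyl pivalate F9. Coupling with 6 under the conditions of step 6, where the ester carbonyl is a weaker director but the site is still the innately most reactive one, would give 2-[5,7-bis(benzyloxy)-8-methoxy-4-oxochromen-2-yl]-4,5-dimethoxyphenyl pivalate F10. Hydrogenolysis would give 2-(5,7-dihydroxy-8-methoxy-4-oxochromen-2-yl)-4,5-dimethoxyphenyl pivalate F11. K2CO3 in MeOH at room temperature then gives 12.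

## Further compounds

F1 | step 6 | 2-bromo-4,5-dimethoxyphenyl dimethylcarbamate | COc1cc(OC(=O)N(C)C)c(Br)cc1OC
F2 | step 6 | 4,5-dimethoxy-2-(4,4,5,5-tetramethyl-1,3,2-dioxaborolan-2-yl)phenyl dimethylcarbamate | COc1cc(OC(=O)N(C)C)c(B2OC(C)(C)C(C)(C)O2)cc1OC
F3 | step 6 | racemic 2-[5,7-bis(benzyloxy)-8-methoxy-4-oxo-2,3-dihydrochromen-2-yl]-4,5-dimethoxyphenyl dimethylcarbamate | COc1cc(OC(=O)N(C)C)c(C2CC(=O)c3c(OCc4ccccc4)cc(OCc4ccccc4)c(OC)c3O2)cc1OC
F4 | step 2 | 1-[4-(benzyloxy)-2,6-dihydroxyphenyl]ethanone | CC(=O)c1c(O)cc(OCc2ccccc2)cc1O
F5 | step 2 | 1-[4-(benzyloxy)-2,6-dihydroxy-3-iodophenyl]ethanone | CC(=O)c1c(O)cc(OCc2ccccc2)c(I)c1O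
F6 | step 2 | 1-[4-(benzyloxy)-2,6-dihydroxy-3-methoxyphenyl]ethanone | CC(=O)c1c(O)cc(OCc2ccccc2)c(OC)c1O
F7 | step 3 | 3-acetyl-4,6-bis(benzyloxy)-2-hydroxybenzaldehyde | CC(=O)c1c(O)c(C=O)c(OCc2ccccc2)cc1OCc1ccccc1
F8 | step 3 | 1-[4,6-bis(benzyloxy)-2,3-dihydroxyphenyl]ethanone | CC(=O)c1c(O)c(O)c(OCc2ccccc2)cc1OCc1ccccc1
F9 | step 8 | 3,4-dimethoxyphenyl pivalate | COc1ccc(OC(=O)C(C)(C)C)cc1OC
F10 | step 8 | 2-[5,7-bis(benzyloxy)-8-methoxy-4-oxochromen-2-yl]-4,5-dimethoxyphenyl pivalate | COc1cc(OC(=O)C(C)(C)C)c(-c2cc(=O)c3c(OCc4ccccc4)cc(OCc4ccccc4)c(OC)c3o2)cc1OC
F11 | step 8 | 2-(5,7-dihydroxy-8-methoxy-4-oxochromen-2-yl)-4,5-dimethoxyphenyl pivalate | COc1cc(OC(=O)C(C)(C)C)c(-c2cc(=O)c3c(O)cc(O)c(OC)c3o2)cc1OC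
A1 | alternative 1 | 2-[2-(benzyloxy)-4,5-dimethoxyphenyl]-5,7-dihydroxy-8-methoxychromen-4-one | COc1cc(OCc2ccccc2)c(-c2cc(=O)c3c(O)cc(O)c(OC)c3o2)cc1OC
A2 | alternative 1 | methyl 6-[2-(benzyloxy)-4,5-dimethoxyphenyl]-2-(methoxymethyl)-4-oxo-4H-pyran-3-carboxylate | COCc1oc(-c2cc(OC)c(OC)cc2OCc2ccccc2)cc(=O)c1C(=O)OC
A3 | alternative 1 | N-methoxy-N-methylacetamide | CON(C)C(C)=O
A4 | alternative 2 | 2-[5-hydroxy-8-methoxy-4-oxo-7-(pivaloyloxy)chromen-2-yl]-4,5-dimethoxyphenyl pivalate | COc1cc(OC(=O)C(C)(C)C)c(-c2cc(=O)c3c(O)cc(OC(=O)C(C)(C)C)c(OC)c3o2)cc1OC
A5 | alternative 2 | 2-[8-methoxy-4-oxo-7-(pivaloyloxy)chromen-2-yl]-4,5-dimethoxyphenyl pivalate | COc1cc(OC(=O)C(C)(C)C)c(-c2cc(=O)c3ccc(OC(=O)C(C)(C)C)c(OC)c3o2)cc1OC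
A6 | alternative 3 | 7-(benzyloxy)-2-[2-(benzyloxy)-4,5-dimethoxyphenyl]-5,8-dihydroxychromen-4-one | COc1cc(OCc2ccccc2)c(-c2cc(=O)c3c(O)cc(OCc4ccccc4)c(O)c3o2)cc1OC
A7 | alternative 3 | 7-(benzyloxy)-2-[2-(benzyloxy)-4,5-dimethoxyphenyl]-5-hydroxychromen-4-one | COc1cc(OCc2ccccc2)c(-c2cc(=O)c3c(O)cc(OCc4ccccc4)cc3o2)cc1OC
A8 | alternative 3 | 7-(benzyloxy)-2-[2-(benzyloxy)-4,5-dimethoxyphenyl]-5-hydroxy-8-methoxychromen-4-one | COc1cc(OCc2ccccc2)c(-c2cc(=O)c3c(O)cc(OCc4ccccc4)c(OC)c3o2)cc1OC
A9 | alternative 3 | 2-(benzyloxy)-4,5-dimethoxybenzoic acid | COc1cc(OCc2ccccc2)c(C(=O)O)cc1OC
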